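**Plan**

- Retrosynthesis (gibberellane numbering): the 15β-OH is taken back to the 16-ene, and the C20-aldehyde/C19-acid pair to a 19,20-anhydride. Ring A is then cut at C1–C10 and C3–C4 (loss of a three-carbon 1,3-dielectrophile). The remaining B/C/D tricycle is cut at C4–C5, C10–C20, C5–C10, C8–C15, C6=C8, C13–C16 and C9–C10, down to cyclohex-2-enone.
- What makes the ring-A event possible: C19 (on C4) and C20 (on C10) are 1,3-diaxial on the α face of ring A, so they can be tied as a six-membered anhydride C19–O–C20 fused to ring B along C5–C10. C4 and C10 are then the two α-carbons of a glutaric anhydride, and a three-carbon chain can bridge them only cis. Ring A becomes the carbocyclic ring of a 3-oxabicyclo[3.3.1]nonane and both quaternary centres are set at once.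
- Forward: ring C is the starting cyclohexenone; ring D is closed by an intramolecular ene reaction (C8–C15, quaternary C8, 16-methylene); ring B by Dieckmann condensation (C5–C10). C20 and the C4 propionate arm are added to ring B, the temporary anhydride ring is made, and ring A follows by double alkylation. The anhydride is then opened to 19-ester/20-acid, C20 is taken to the aldehyde, and C15 is oxygenated last.
- Stereochemistry: C13 comes from a Rh/(R)-BINAP 1,4-addition (the only external source). C8 and C9 are relayed from C13 in the ene closure. C10 (temporary) and C5 arise by anti additions on ring B, C6 by equilibration. C4 and C10 are fixed by the anhydride tether. C15 comes from exo-face hydride delivery to the 15-ketone.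

Key step: step 14

Remark: gibberellane atom numbers are used throughout (ring A C1–C5/C10; ring B C5, C6, C8–C10; ring C C8, C9, C11–C14; ring D C8, C13–C16; C7 on C6, C17 on C16, C18 and C19 on C4, C20 on C10). α and β refer to the usual gibberellin drawing (H5 and H9 β; C19 and C20 α; 15β = endo, on the side of C11–C12). The C19 carbonyl of the bridged anhydride is assumed to be the less hindered one.

**Route**

Step 1
Reactants: 1 cyclohex-2-en-1-one; 2 tert-butyl bromoacetate
Product: 3 tert-butyl 2-(2-oxocyclohex-3-en-1-yl)acetate (racemic)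
Conditions: LDA (1.05 equiv), THF, −78 °C; then 2, DMPU, −78 → −30 °C
Reagents that add atoms: none
Why: Kinetic α′-deprotonation of the enone gives the cross-conjugated lithium enolate, which is C-alkylated by the activated bromide (enolate alkylation); the new centre (future C9) is racemic and epimerisable, so it needs no control here.

Step 2
Reactants: 3 tert-butyl 2-(2-oxocyclohex-3-en-1-yl)acetate; 4 2-isopropenyl-4,4,5,5-tetramethyl-1,3,2-dioxaborolane
Product: 5 tert-butyl 2-[(1S,4R)-2-oxo-4-(prop-1-en-2-yl)cyclohexyl]acetate
Conditions: Rh(acac)(C2H4)2 (3 mol %), (R)-BINAP (3.3 mol %), K3PO4 (0.5 equiv), dioxane/H2O 10:1, 80 °C; then DBU (0.2 equiv), CH2Cl2, 25 °C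
Reagents that add atoms: none
Why: The Hayashi–Miyaura rhodium-catalysed 1,4-addition of the alkenylboronate should set C13 (4R) under control of (R)-BINAP regardless of the remote C9 centre, and DBU then equilibrates C9 to the trans-1,4 (diequatorial, 1S) ketone.

Step 3
Reactants: 5 tert-butyl 2-[(1S,4R)-2-oxo-4-(prop-1-en-2-yl)cyclohexyl]acetate; 6 diallyl malonate
Product: 7 diallyl 2-[(2S,5R)-2-(2-tert-butoxy-2-oxoethyl)-5-(prop-1-en-2-yl)cyclohexylidene]malonate
Conditions: TiCl4 (2 equiv), pyridine (4 equiv), THF, 0 → 25 °C
Reagents that add atoms: none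
Why: Knoevenagel condensation of the ketone with the malonate (TiCl4/pyridine variant, buffered so that the tert-butyl ester survives) should give the tetrasubstituted alkylidene malonate, in which A(1,3) strain places the C9 side chain axial; no new stereocentre is formed.

Step 4
Reactants: 7 diallyl 2-[(2S,5R)-2-(2-tert-butoxy-2-oxoethyl)-5-(prop-1-en-2-yl)cyclohexylidene]malonate
Product: 8 C/D bicyclic triester (diallyl 2-[2-(2-tert-butoxy-2-oxoethyl)-6-methylenebicyclo[3.2.1]oct-1-yl]malonate; side chain anti to the two-carbon bridge)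
Conditions: FeCl3 on neutral Al2O3 (20 mol % FeCl3), CH2Cl2, −40 → 0 °C
Reagents that add atoms: none
Why: An intramolecular Lewis-acid-promoted ene reaction between the alkylidene malonate (enophile) and the axial isopropenyl group (ene) should form C8–C15, move a methyl hydrogen to C6 and leave the exocyclic 16-methylene; quaternary C8 is dictated by C13 because the bicyclo[3.2.1]octane can close only on the face of the isopropenyl group, which is anti to the axial C9 side chain (H9 syn to C15).

Step 5
Reactants: 8 C/D bicyclic triester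
Product: 9 B/C/D tricyclic β-keto diester (5-oxo; 10-CO2tBu; 6-CO2allyl; 9βH; 16-ene)
Conditions: NaH (1.2 equiv), allyl alcohol (5 equiv), toluene, 80 °C; AcOH quench
Reagents that add atoms: none
Why: In this reversible, thermodynamically controlled Dieckmann condensation (sodium allyloxide) the tert-butyl acetate enolate (C10) attacks one malonate allyl ester to close ring B (C5–C10) and the doubly stabilised β-keto diester enolate drains the equilibrium, whereas attack of the malonate anion on the hindered tert-butyl ester would give a product that cannot be enolised between its carbonyl groups and reverts; ring B is cis-fused to ring C because the two arms on C8 and C9 are gauche (C6 and C10 are enolised and undefined).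

Step 6
Reactants: 9 B/C/D tricyclic β-keto diester
Product: 11 B/C/D tricyclic keto ester (5-oxo; 6-CO2allyl; 16-ene), via β-keto acid 10 (not isolated)
Conditions: TMSOTf (3 equiv), 2,6-lutidine (4 equiv), CH2Cl2, 0 °C; then MeOH; then toluene, 60 °C
Reagents that add atoms: none
Why: Non-protic cleavage of the tert-butyl ester (which spares the acid-sensitive 16-methylene and the allyl ester) followed by decarboxylation of the β-keto acid removes the activating carboxyl from C10.

Step 7
Reactants: 11 B/C/D tricyclic keto ester; 12 4-methoxybenzyl chloromethyl ether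
Product: 13 10β-(4-methoxybenzyloxymethyl) keto ester
Conditions: LDA (2.2 equiv), THF, 0 °C; then 12, −78 → 0 °C
Reagents that add atoms: none
Why: γ-Alkylation of the β-keto ester dianion occurs only at the more basic C10 carbanion and anti to C11 on the adjacent C9, which puts the new C20 arm on the β face (trans to C11, also the thermodynamic epimer).

Step 8
Reactants: 13 10β-(4-methoxybenzyloxymethyl) keto ester
Product: 14 5-hydroxy ester
Conditions: NaBH4, MeOH, 0 °C
Reagents that add atoms: none
Why: NaBH4 reduces the ring ketone but not the esters (chemoselective carbonyl reduction), and the carbinol configuration is irrelevant because the oxygen is eliminated in step 9.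

Step 9
Reactants: 14 5-hydroxy ester
Product: 16 cyclopentene ester (5,6-ene; 6-CO2allyl; 10β-CH2OPMB), via mesylate 15 (not isolated)
Conditions: MsCl, Et3N, CH2Cl2, 0 °C; then DBU, 25 → 40 °C
Reagents that add atoms: none
Why: Mesylation and E1cB elimination towards the acidic C6–H should give the conjugated cyclopentenecarboxylate, and because C10 carries only an ether arm its γ-hydrogen is not activated by a second carbonyl group and should not quench the nucleophile of step 10.

Step 10
Reactants: 16 cyclopentene ester; 17 tert-butyl propionate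
Product: 18 Michael adduct (5α-CH(CH3)CO2tBu; 5βH; 6β-CO2allyl; 10β-CH2OPMB)
Conditions: LDA (1.3 equiv), 17 (1.4 equiv), THF, −78 °C; add 16, −78 → −40 °C; aq. NH4Cl; then DBU (1 equiv), toluene, 60 °C
Reagents that add atoms: none
Why: Michael addition of the lithium ester enolate to the enoate forms C4–C5 anti to the adjacent β-oriented C20 arm (C4 α, H5 β), DBU then equilibrates C6 to the ester trans to C4 (C7 β), and C4 is left as a mixture because it is enolised again in step 14.

Step 11
Reactants: 18 Michael adduct
Product: 19 20-alcohol (19-tert-butyl ester)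
Conditions: DDQ (1.3 equiv), CH2Cl2/pH 7 buffer 18:1, 0 → 25 °C
Reagents that add atoms: none
Why: Oxidative cleavage of the 4-methoxybenzyl ether by DDQ (benzylic hydride abstraction, then hemiacetal hydrolysis) frees the C20 alcohol without touching alkenes or esters, and the trans arrangement of C20 and C4 prevents lactonisation.

Step 12
Reactants: 19 20-alcohol
Product: 20 20-acid 19-tert-butyl ester
Conditions: TEMPO (20 mol %), PhI(OAc)2 (2.5 equiv), MeCN/H2O 1:1, 25 °C
Reagents that add atoms: water, O
Why: TEMPO/PhI(OAc)2 oxidation in aqueous acetonitrile takes the primary alcohol through the aldehyde hydrate to the C20 carboxylic acid under nearly neutral conditions that spare the 16-ene.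

Step 13
Reactants: 20 20-acid 19-tert-butyl ester
Product: 22 tricyclic glutaric anhydride (19,20-anhydride; 5βH; 10βH; 6β-CO2allyl), via diacid 21 (not isolated)
Conditions: TMSOTf (3 equiv), 2,6-lutidine (4 equiv), CH2Cl2, 0 °C; MeOH; then Ac2O, NaOAc (0.3 equiv), 120 °C
Reagents that add atoms: none
Why: Non-protic tert-butyl ester cleavage followed by dehydration of the 1,5-diacid in hot Ac2O/NaOAc should give the six-membered anhydride, with epimerisation of the enolisable C10 (and C4) so that the ring is cis-fused to ring B on the α face defined by C5; the C10 configuration is not critical, because this centre is enolised again in step 14.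

Step 14
Reactants: 22 tricyclic glutaric anhydride; 23 1-chloro-3-iodopropane
Product: 25 tetracyclic 19,20-anhydride 7-allyl ester (ring A closed; C20 α; C18 β; 5βH), via chloride 24 (not isolated)
Conditions: LDA (1.05 equiv), THF/DMPU, −78 °C; 23 (1.05 equiv), −78 → −30 °C; then LDA (1.2 equiv), −78 → 25 °C
Reagents that add atoms: none
Why: Proposed new method: the first equivalent of LDA removes the C4–H of the glutaric anhydride and the tetrasubstituted lithium enolate is C-alkylated by the iodide end of 23 on the face anti to C6 to give chloride 24, and the second equivalent enolises C10, whose carbanion closes ring A by intramolecular displacement of chloride (6-exo-tet, chair), so that C3–C4 and C1–C10 are made in one flask; should C10 be enolised first, the same two bonds would form in the reverse order. The closest known reaction type is the stepwise one-pot α,α′-dialkylation of cycloalkane-1,3-dicarboxylic esters with 1,3-dihalopropanes to give bicyclo[3.3.1]nonane-1,5-dicarboxylates; new here is the enolate chemistry of a cyclic anhydride, which should hold because ketene-forming ring-opening of the enolate is reversible within the tether and intermolecular self-acylation is slowed by the hindered, fully substituted enolate carbons at −78 °C. Both new quaternary centres are set by the anhydride bridge: C19 and C20 must finish cis (1,3-diaxial) in the 3-oxabicyclo[3.3.1]nonane, and because the first alkylation takes the face of the anhydride ring anti to C6 (syn to H5), the three-carbon chain spans that face, which makes C20 α, C18 β and ring A trans-fused to ring B. The step needs C- over O-alkylation (soft iodide, lithium counter-ion), a single alkylation in the first stage (one equivalent of base, iodide far more reactive than chloride) and enolisation of the anhydride and not of the C7 allyl ester, which the higher acidity of the anhydride α-hydrogens and the shielding of C6–H by quaternary C8 should secure at −78 °C.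

Step 15
Reactants: 25 tetracyclic 19,20-anhydride 7-allyl ester
Product: 26 tetracyclic 20-acid 7,19-diallyl ester
Conditions: allyl alcohol (5 equiv), NaH (1.5 equiv), THF, 0 → 25 °C; dilute aqueous HCl work-up
Reagents that add atoms: allyl alcohol, C=CCO
Why: Alcoholysis of the anhydride by sodium allyloxide should occur at the less hindered C19 carbonyl (C20 is shielded by C9, C11 and C14) to give the 19-allyl ester and the free 20-acid, while ester exchange at C7 is degenerate.

Step 16
Reactants: 26 tetracyclic 20-acid 7,19-diallyl ester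
Product: 28 20-aldehyde 7,19-diallyl ester, via acyl chloride 27 (not isolated)
Conditions: (COCl)2 (1.5 equiv), DMF (cat.), CH2Cl2, 0 °C, then evaporation below 20 °C; LiAlH(OtBu)3 (1.1 equiv), THF, −78 °C
Reagents that add atoms: none
Why: The hindered acid is converted into its chloride (kept cold to avoid ester participation) and reduced by the bulky LiAlH(OtBu)3, which stops at the neopentyl aldehyde and leaves allyl esters alone (acid chloride to aldehyde reduction).

Step 17
Reactants: 28 20-aldehyde 7,19-diallyl ester
Product: 29 15α-hydroxy 20-aldehyde diallyl ester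
Conditions: SeO2 (0.5 equiv), t-BuOOH (3 equiv, in decane), CH2Cl2, 0 → 25 °C
Reagents that add atoms: tert-butyl hydroperoxide, CC(C)(C)OO (terminal oxygen source, relayed by SeO2, O=[Se]=O)
Why: Riley allylic oxidation (ene reaction of SeO2, then [2,3]-shift) can engage only the C15 methylene of the 16-ene, since C13 is a bridgehead, and should deliver oxygen from the open exo face (syn to C14) to give the 15α alcohol.

Step 18
Reactants: 29 15α-hydroxy 20-aldehyde diallyl ester
Product: 30 15-oxo 20-aldehyde diallyl ester
Conditions: MnO2 (activated, 20 equiv), CH2Cl2, 25 °C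
Reagents that add atoms: none
Why: MnO2 oxidises only the allylic alcohol, giving the 15-oxo-16-ene enone and leaving the C20 aldehyde untouched.

Step 19
Reactants: 30 15-oxo 20-aldehyde diallyl ester
Product: 31 15β-hydroxy 20-aldehyde diallyl ester (diallyl ester of the target)
Conditions: NaBH4 (1.0 equiv), CeCl3·7H2O (1.2 equiv), MeOH, −78 °C
Reagents that add atoms: none
Why: Luche reduction gives 1,2-addition to the enone with hydride arriving from the exo face (syn to C14), so that the hydroxyl ends endo (15β, syn to C11–C12), and under these conditions a ketone is reduced in preference to an aldehyde, here a neopentyl one.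

Step 20
Reactants: 31 15β-hydroxy 20-aldehyde diallyl ester
Product: 32 target gibberellin (15β-hydroxy-20-oxogibberell-16-ene-7,19-dioic acid)
Conditions: Pd(PPh3)4 (5 mol %), morpholine (10 equiv), THF, 25 °C; then dilute aqueous citric acid to pH 3
Reagents that add atoms: none
Why: Tsuji–Trost deallylation with zerovalent palladium and morpholine removes both allyl esters under neutral conditions that tolerate the aldehyde, the allylic alcohol and the 16-ene, giving the target.

**Compound list**

1 | cyclohex-2-en-1-one | O=C1C=CCCC1 | starting material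
2 | tert-butyl bromoacetate | CC(C)(C)OC(=O)CBr | starting material
3 | tert-butyl 2-(2-oxocyclohex-3-en-1-yl)acetate (racemic) | O=C1C=CCCC1CC(=O)OC(C)(C)C | intermediate
4 | 2-isopropenyl-4,4,5,5-tetramethyl-1,3,2-dioxaborolane | C=C(C)B1OC(C)(C)C(C)(C)O1 | starting material
5 | tert-butyl 2-[(1S,4R)-2-oxo-4-(prop-1-en-2-yl)cyclohexyl]acetate | CC(=C)[C@@H]1CC[C@@H](CC(=O)OC(C)(C)C)C(=O)C1 | intermediate
6 | diallyl malonate | C=CCOC(=O)CC(=O)OCC=C | starting material
7 | diallyl 2-[(2S,5R)-2-(2-tert-butoxy-2-oxoethyl)-5-(prop-1-en-2-yl)cyclohexylidene]malonate | CC(=C)[C@@H]1CC[C@@H](CC(=O)OC(C)(C)C)C(=C(C(=O)OCC=C)C(=O)OCC=C)C1 | intermediate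
8 | C/D bicyclic triester: diallyl 2-[2-(2-tert-butoxy-2-oxoethyl)-6-methylenebicyclo[3.2.1]oct-1-yl]malonate, side chain (C9) anti to the C15–C16 bridge | C=C1[C@@H]2CC[C@@H](CC(=O)OC(C)(C)C)[C@@](C(C(=O)OCC=C)C(=O)OCC=C)(C2)C1 | intermediate
9 | B/C/D tricyclic β-keto diester (5-oxo; 10-CO2tBu; 6-CO2allyl; 9βH; 16-ene; C6 and C10 enolisable) | C=C1[C@@H]2CC[C@H]3C(C(=O)OC(C)(C)C)C(=O)C(C(=O)OCC=C)[C@]3(C2)C1 | intermediate
10 | β-keto acid (10-CO2H analogue of 9) | C=C1[C@@H]2CC[C@H]3C(C(=O)O)C(=O)C(C(=O)OCC=C)[C@]3(C2)C1 | intermediate (not isolated)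
11 | B/C/D tricyclic keto ester (5-oxo; 6-CO2allyl; 9βH; 16-ene) | C=C1[C@@H]2CC[C@H]3CC(=O)C(C(=O)OCC=C)[C@]3(C2)C1 | intermediate
12 | 4-methoxybenzyl chloromethyl ether | COc1ccc(COCCl)cc1 | starting material
13 | 10β-(4-methoxybenzyloxymethyl) keto ester | C=C1[C@@H]2CC[C@H]3[C@H](COCc4ccc(OC)cc4)C(=O)C(C(=O)OCC=C)[C@]3(C2)C1 | intermediate
14 | 5-hydroxy ester (carbinol epimers) | C=C1[C@@H]2CC[C@H]3[C@H](COCc4ccc(OC)cc4)C(O)C(C(=O)OCC=C)[C@]3(C2)C1 | intermediate
15 | 5-mesylate of 14 | C=C1[C@@H]2CC[C@H]3[C@H](COCc4ccc(OC)cc4)C(OS(C)(=O)=O)C(C(=O)OCC=C)[C@]3(C2)C1 | intermediate (not isolated)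
16 | cyclopentene ester (5,6-ene; 6-CO2allyl; 10β-CH2OPMB) | C=C1[C@@H]2CC[C@H]3[C@H](COCc4ccc(OC)cc4)C=C(C(=O)OCC=C)[C@]3(C2)C1 | intermediate
17 | tert-butyl propionate | CCC(=O)OC(C)(C)C | starting material
18 | Michael adduct (5α-CH(CH3)CO2tBu, C4 epimers; 5βH; 6β-CO2allyl; 10β-CH2OPMB) | C=C1[C@@H]2CC[C@H]3[C@H](COCc4ccc(OC)cc4)[C@@H](C(C)C(=O)OC(C)(C)C)[C@H](C(=O)OCC=C)[C@]3(C2)C1 | intermediate
19 | 20-alcohol (19-tert-butyl ester) | C=C1[C@@H]2CC[C@H]3[C@H](CO)[C@@H](C(C)C(=O)OC(C)(C)C)[C@H](C(=O)OCC=C)[C@]3(C2)C1 | intermediate
20 | 20-acid 19-tert-butyl ester | C=C1[C@@H]2CC[C@H]3[C@H](C(=O)O)[C@@H](C(C)C(=O)OC(C)(C)C)[C@H](C(=O)OCC=C)[C@]3(C2)C1 | intermediate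
21 | 19,20-diacid (7-allyl ester) | C=C1[C@@H]2CC[C@H]3[C@H](C(=O)O)[C@@H](C(C)C(=O)O)[C@H](C(=O)OCC=C)[C@]3(C2)C1 | intermediate (not isolated)
22 | tricyclic glutaric anhydride (19,20-anhydride cis-fused to ring B; 5βH; 10βH; 6β-CO2allyl; C4 epimers) | C=C1[C@@H]2CC[C@H]3[C@H]4C(=O)OC(=O)C(C)[C@H]4[C@H](C(=O)OCC=C)[C@]3(C2)C1 | intermediate
23 | 1-chloro-3-iodopropane | ClCCCI | starting material
24 | 4-(3-chloropropyl) anhydride (chain syn to H5) | C=C1[C@@H]2CC[C@H]3[C@H]4C(=O)OC(=O)[C@](C)(CCCCl)[C@H]4[C@H](C(=O)OCC=C)[C@]3(C2)C1 | intermediate (not isolated)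
25 | tetracyclic 19,20-anhydride 7-allyl ester (gibberell-16-ene-7,19,20-trioic acid 19,20-anhydride 7-allyl ester; C20 α; C18 β; 5βH) | C=C1[C@@H]2CC[C@H]3[C@@]45CCC[C@@](C)(C(=O)OC4=O)[C@H]5[C@H](C(=O)OCC=C)[C@]3(C2)C1 | intermediate
26 | tetracyclic 20-acid 7,19-diallyl ester (free 20-carboxylic acid) | C=C1[C@@H]2CC[C@H]3[C@]4(C(=O)O)CCC[C@@](C)(C(=O)OCC=C)[C@H]4[C@H](C(=O)OCC=C)[C@]3(C2)C1 | intermediate
27 | 20-acyl chloride of 26 | C=C1[C@@H]2CC[C@H]3[C@]4(C(Cl)=O)CCC[C@@](C)(C(=O)OCC=C)[C@H]4[C@H](C(=O)OCC=C)[C@]3(C2)C1 | intermediate (not isolated)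
28 | 20-aldehyde 7,19-diallyl ester (diallyl 20-oxogibberell-16-ene-7,19-dioate) | C=C1[C@@H]2CC[C@H]3[C@]4(C=O)CCC[C@@](C)(C(=O)OCC=C)[C@H]4[C@H](C(=O)OCC=C)[C@]3(C2)C1 | intermediate
29 | 15α-hydroxy 20-aldehyde diallyl ester (15-OH exo, syn to C14) | C=C1[C@@H]2CC[C@H]3[C@]4(C=O)CCC[C@@](C)(C(=O)OCC=C)[C@H]4[C@H](C(=O)OCC=C)[C@]3(C2)[C@H]1O | intermediate
30 | 15-oxo 20-aldehyde diallyl ester | C=C1[C@@H]2CC[C@H]3[C@]4(C=O)CCC[C@@](C)(C(=O)OCC=C)[C@H]4[C@H](C(=O)OCC=C)[C@]3(C2)C1=O | intermediate
31 | 15β-hydroxy 20-aldehyde diallyl ester (15-OH endo; diallyl ester of the target) | C=C1[C@@H]2CC[C@H]3[C@]4(C=O)CCC[C@@](C)(C(=O)OCC=C)[C@H]4[C@H](C(=O)OCC=C)[C@]3(C2)[C@@H]1O | intermediate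
32 | target gibberellin: 15β-hydroxy-20-oxogibberell-16-ene-7,19-dioic acid | C=C1[C@@H]2CC[C@H]3[C@]4(C=O)CCC[C@@](C)(C(=O)O)[C@H]4[C@H](C(=O)O)[C@]3(C2)[C@@H]1O | target

**Step count and risks**

Total step count: 20. Longest linear sequence: 20 steps (1 to 32, fully linear).

Steps most likely to fail:

Step 14 (the step that carries the label). The lithium enolate of the anhydride may open to a ketene carboxylate and be acylated, may alkylate on oxygen, or the second enolisation may be too slow, so that ring closure does not compete with decomposition. The fallback uses known chemistry and sets out from diacid 21, which is isolated after the ester cleavage of step 13 instead of being dehydrated. Both acids are esterified with 2-(trimethylsilyl)ethanol (EDC·HCl, DMAP, CH2Cl2) to give the bis[2-(trimethylsilyl)ethyl] ester F1. F1 is then submitted to the established stepwise one-pot dialkylation of 1,3-diesters (LDA, then 23; LDA again, THF/DMPU, −78 → 25 °C) to give the ring-A triester F2. In this open-chain mode the 4,10-cis relationship is not enforced and the C6–H of the allyl ester is protected only by its hindered position, so the cis-diaxial diastereomer would have to be separated. TBAF in THF then cleaves the two silylethyl esters to give the 19,20-diacid F3, and Ac2O closes F3 to anhydride 25 (only the cis-diacid can close), where the route is rejoined.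

Step 4. The alkylidene malonate may isomerise to the unreactive β,γ-unsaturated (endocyclic) isomer, or the Lewis acid may shift the new 16-ene into the ring, faster than C8–C15 bond formation. The fallback replaces the ene reaction by a Hosomi–Sakurai cyclisation and sets out from enone 3. Commercial 2-bromo-3-(trimethylsilyl)propene is converted (t-BuLi, then 2-isopropoxy-4,4,5,5-tetramethyl-1,3,2-dioxaborolane, THF, −78 °C) into the allylsilane boronate F4. The same Rh(acac)(C2H4)2/(R)-BINAP 1,4-addition and DBU equilibration, run on 3 with F4, give the allylsilane ketone F5. Knoevenagel condensation of F5 with 6 (TiCl4, pyridine) gives the alkylidene malonate F6. EtAlCl2 in CH2Cl2 at −78 °C then triggers intramolecular conjugate allylation with loss of the silyl group, which forms C8–C15 and the 16-methylene and returns to 8.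

Step 15. The alkoxide may open the anhydride at the C20 carbonyl instead of C19, which would give the wrong half ester. The fallback turns exactly that reversed site preference to advantage and sets out from 25. If C20 proves the more reactive carbonyl, LiAlH(OtBu)3 (THF, −78 → −20 °C) should reduce it to the lactol, which is the ring-chain tautomer of the 20-aldehyde 19-acid 7-allyl ester F7. Allylation of F7 (allyl bromide, Cs2CO3, DMF) gives 28, where the route is rejoined with step 16 no longer needed.

Further compounds
F1 | step 14 | bis[2-(trimethylsilyl)ethyl] 19,20-diester of 21 (7-allyl ester) | C=C1[C@@H]2CC[C@H]3[C@H](C(=O)OCC[Si](C)(C)C)[C@@H](C(C)C(=O)OCC[Si](C)(C)C)[C@H](C(=O)OCC=C)[C@]3(C2)C1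
F2 | step 14 | 7-allyl 19,20-bis[2-(trimethylsilyl)ethyl] gibberell-16-ene-7,19,20-trioate | C=C1[C@@H]2CC[C@H]3[C@]4(C(=O)OCC[Si](C)(C)C)CCC[C@@](C)(C(=O)OCC[Si](C)(C)C)[C@H]4[C@H](C(=O)OCC=C)[C@]3(C2)C1
F3 | step 14 | gibberell-16-ene-7,19,20-trioic acid 7-allyl ester (19,20-diacid) | C=C1[C@@H]2CC[C@H]3[C@]4(C(=O)O)CCC[C@@](C)(C(=O)O)[C@H]4[C@H](C(=O)OCC=C)[C@]3(C2)C1
F4 | step 4 | 4,4,5,5-tetramethyl-2-[3-(trimethylsilyl)prop-1-en-2-yl]-1,3,2-dioxaborolane | C[Si](C)(C)CC(=C)B1OC(C)(C)C(C)(C)O1
F5 | step 4 | tert-butyl 2-[(1S,4R)-2-oxo-4-(3-(trimethylsilyl)prop-1-en-2-yl)cyclohexyl]acetate | C[Si](C)(C)CC(=C)[C@@H]1CC[C@@H](CC(=O)OC(C)(C)C)C(=O)C1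
F6 | step 4 | diallyl 2-[(2S,5R)-2-(2-tert-butoxy-2-oxoethyl)-5-(3-(trimethylsilyl)prop-1-en-2-yl)cyclohexylidene]malonate | C[Si](C)(C)CC(=C)[C@@H]1CC[C@@H](CC(=O)OC(C)(C)C)C(=C(C(=O)OCC=C)C(=O)OCC=C)C1
F7 | step 15 | 20-oxogibberell-16-ene-7,19-dioic acid 7-allyl ester (free 19-acid) | C=C1[C@@H]2CC[C@H]3[C@]4(C=O)CCC[C@@](C)(C(=O)O)[C@H]4[C@H](C(=O)OCC=C)[C@]3(C2)C1
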